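**Retrosynthetic overview**

1. Locants: ring O1, C2 (side-chain carbon), C3, C4, C5 (butyl carbon); side chain C1'H2–C2'(=O)–tetradecyl. C2'–C3' is cut to a Weinreb amide plus tetradecylmagnesium bromide. The C3 methylene is traced back to a C3 ketone, removed by reduction and radical deoxygenation.
2. The key cut is C4–C5 of the only ring. C5 is an ether carbon bearing one hydrogen. In the open-chain n-pentyl ether on O1, the O–CH2 hydrogens therefore lie 1,5 to a carbene at C4 along C4–C3(=O)–C2–O1–C5, so a diazomethyl ketone can close the oxolan-3-one by C–H insertion.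
3. The diazoketone comes from (S)-malic acid (C2 with its configuration, C3, C1', C2') and pentanal (C5 plus butyl). A dioxolanone acetal ties the hydroxyl to the proximal carboxyl, the distal carboxyl is methylated, and reductive acetal opening gives the pentyl ether while freeing only the carboxyl that becomes C3.
4. This entry is chosen for three reasons: a primary pentyl group is transferred poorly by cation-type alkylating agents, alkoxide conditions eliminate malates to fumarates, and saponification does not reliably distinguish the two esters of an O-alkyl malate.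
5. Ring order: temporary dioxolanone (step 1, opened in step 3), oxolane (step 5), temporary cis-fused γ-lactone C3–O–C2' (step 6, opened in step 7).

Key step: step 5

Assumption: the acetal carbon of 3 and 4 is drawn as the cis epimer expected to prevail and is erased in step 3, so either epimer serves; ethereal diazomethane is taken as a freshly generated stock reagent.

**Step 1**
Reactants: 1 (S)-malic acid; 2 pentanal
Product: 3 2-[(2S,4S)-2-butyl-5-oxo-1,3-dioxolan-4-yl]acetic acid
Conditions: TsOH·H2O (cat.), cyclohexane, Dean–Stark, reflux
Reagents that add atoms: none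
Why: Acid-catalysed acetalisation of an α-hydroxy acid closes the five-membered dioxolanone in preference to the six-membered ring through the distal carboxyl, so one operation masks the hydroxyl with the proximal carboxyl, leaves the distal carboxyl free and attaches all five carbons of the future pentyl ether without touching the malate stereocentre, while the acetal carbon should form mainly cis under equilibrating conditions.

**Step 2**
Reactants: 3 2-[(2S,4S)-2-butyl-5-oxo-1,3-dioxolan-4-yl]acetic acid
Product: 4 methyl 2-[(2S,4S)-2-butyl-5-oxo-1,3-dioxolan-4-yl]acetate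
Conditions: CH2N2, Et2O, 0 °C
Reagents that add atoms: diazomethane, C=[N+]=[N-]
Why: Diazomethane esterification (proton transfer, then SN2 on methyldiazonium) methylates only the free carboxylic acid under neutral conditions, so the acid- and base-labile dioxolanone and the stereocentre stay intact.

**Step 3**
Reactants: 4 methyl 2-[(2S,4S)-2-butyl-5-oxo-1,3-dioxolan-4-yl]acetate
Product: 5 (2S)-4-methoxy-4-oxo-2-(pentyloxy)butanoic acid
Conditions: Et3SiH, TiCl4, CH2Cl2, −78 to −20 °C; then H2O
Reagents that add atoms: none
Why: In this reductive acetal opening (ionic hydrogenation) TiCl4 binds the ring carbonyl, the acetal C–O(acyl) bond ionises because carboxylate is the better leaving group, and Et3SiH reduces the oxocarbenium ion held on the ether oxygen, which gives the n-pentyl ether and frees only the proximal carboxyl without base and without touching the stereocentre.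

**Step 4**
Reactants: 5 (2S)-4-methoxy-4-oxo-2-(pentyloxy)butanoic acid
Product: 7 methyl (3S)-5-diazo-4-oxo-3-(pentyloxy)pentanoate, via isobutyl carbonic mixed anhydride 6 (not isolated)
Conditions: i-BuOCOCl, N-methylmorpholine, THF, −20 °C; then CH2N2 (excess), Et2O, −20 °C to rt
Reagents that add atoms: isobutyl chloroformate, CC(C)COC(=O)Cl (atoms kept only in 6); diazomethane, C=[N+]=[N-]
Why: Acylation of diazomethane by a mixed carbonic anhydride (first stage of the Arndt–Eistert sequence), well established on N-protected aspartic β-esters of the same frame, activates the acid at low temperature without ketene formation or acyl/ester interchange across the succinate unit, so the α-alkoxy stereocentre is kept.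

**Step 5**
Reactants: 7 methyl (3S)-5-diazo-4-oxo-3-(pentyloxy)pentanoate
Product: 8 methyl 2-[(2S,5R)-5-butyl-3-oxooxolan-2-yl]acetate
Conditions: Rh2(OAc)4 (1 mol %), CH2Cl2, rt, slow addition of 7 at high dilution
Reagents that add atoms: none
Why: Dirhodium tetraacetate, a dimer of divalent rhodium, takes up the diazo carbon and expels N2 to give an electrophilic rhodium-bound carbene at C4, and an O–CH2 hydrogen of the pentyl ether, made hydridic by the lone pair of O1, is transferred while C4–C5 forms in one concerted, asynchronous three-centre event that releases the catalyst. The closest known reaction type is the dirhodium carboxylate-catalysed C–H insertion of α'-alkoxy diazomethyl ketones next to the ether oxygen, which delivers cis-2,5-disubstituted oxolan-3-ones. The oxolane closes by 1,5-insertion, that is by C4–C5 bond formation across the chain C4–C3(=O)–C2–O1–C5. The new stereocentre C5 is controlled by C2, because in the envelope-like transition state the butyl group and the CH2CO2Me arm both take pseudo-equatorial positions, so one of the two diastereotopic hydrogens reacts with retention and the cis (2S,5R) ketone should prevail, while C2 itself is not touched. The step needs site selectivity and chemoselectivity, and the substrate secures both: the only other atom in 1,5-relation is the ester carbon, which carries no hydrogen, insertion at C1' would give a cyclobutanone at a C–H bond deactivated by the ester, the next pentyl methylene is unactivated and would need a six-membered ring, and attack of O1 on the carbene would need a strained four-membered oxonium ylide. Slow addition at high dilution holds back carbene dimerisation, and the weakly nucleophilic ester carbonyl, which could form a six-membered carbonyl ylide reversibly, finds no trapping partner.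

**Step 6**
Reactants: 8 methyl 2-[(2S,5R)-5-butyl-3-oxooxolan-2-yl]acetate
Product: 10 (3aS,5R,6aS)-5-butylhexahydrofuro[3,2-b]furan-2-one, via all-cis hydroxy ester 9 (not isolated)
Conditions: NaBH4, MeOH, −40 °C; then CSA (cat.), CH2Cl2, rt
Reagents that add atoms: none
Why: Fast hydride reduction from the face opposite the two cis substituents should place the C3 hydroxyl syn to the C2 arm (3S) before C2 can enolise, and acid-catalysed lactonisation then takes this γ-hydroxy ester fully into the cis-fused bicyclic lactone, while any 3-epimer stays a hydroxy ester and converges on 13 through steps 7 to 9 because C3 loses its oxygen there.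

**Step 7**
Reactants: 10 (3aS,5R,6aS)-5-butylhexahydrofuro[3,2-b]furan-2-one
Product: 11 2-[(2S,3S,5R)-5-butyl-3-hydroxyoxolan-2-yl]-N-methoxy-N-methylacetamide
Conditions: MeNH(OMe)·HCl, AlMe3, CH2Cl2, 0 °C to rt; then aq potassium sodium tartrate; used without delay
Reagents that add atoms: N,O-dimethylhydroxylamine hydrochloride, CNOC.Cl
Why: Aluminium amide aminolysis (Weinreb amidation) opens the lactone at the acyl carbon under Lewis acidic, non-basic conditions, so no enolate forms, the β-alkoxy link at C2 cannot open by retro-oxa-Michael reaction, and no stereocentre is affected.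

**Step 8**
Reactants: 11 2-[(2S,3S,5R)-5-butyl-3-hydroxyoxolan-2-yl]-N-methoxy-N-methylacetamide
Product: 12 O-[(2S,3S,5R)-5-butyl-2-{2-[methoxy(methyl)amino]-2-oxoethyl}oxolan-3-yl] O-phenyl carbonothioate
Conditions: PhOC(S)Cl, pyridine, DMAP (cat.), CH2Cl2, 0 °C to rt
Reagents that add atoms: O-phenyl chlorothionoformate, ClC(=S)Oc1ccccc1
Why: Thioacylation of the secondary alcohol with a reactive chlorothionoformate under amine catalysis is chosen over the NaH/CS2/MeI xanthate protocol, whose alkoxide would relactonise and whose base would enolise the β-alkoxy amide.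

**Step 9**
Reactants: 12 O-[(2S,3S,5R)-5-butyl-2-{2-[methoxy(methyl)amino]-2-oxoethyl}oxolan-3-yl] O-phenyl carbonothioate
Product: 13 2-[(2R,5R)-5-butyloxolan-2-yl]-N-methoxy-N-methylacetamide
Conditions: Bu3SnH, AIBN (cat.), toluene, 85 °C
Reagents that add atoms: none
Why: In this Barton–McCombie deoxygenation the stannyl radical adds to C=S, the C3–O bond fragments to a secondary ring radical that takes hydrogen from Bu3SnH, the unstrained ether C–O bond β to the radical does not cleave, and C2 and C5 are not involved, so the cis relation is kept and the C2 descriptor changes to R by priority only.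

**Step 10**
Reactants: 14 1-bromotetradecane
Product: 15 tetradecylmagnesium bromide
Conditions: Mg turnings, I2 (cat.), THF, 40 °C
Reagents that add atoms: magnesium, [Mg]
Why: Grignard reagent formation by insertion of magnesium into a primary C–Br bond is routine for long-chain bromides in THF.

**Step 11**
Reactants: 13 2-[(2R,5R)-5-butyloxolan-2-yl]-N-methoxy-N-methylacetamide; 15 tetradecylmagnesium bromide
Product: 17 1-[(2R,5R)-5-butyloxolan-2-yl]hexadecan-2-one, via chelated magnesium hemiaminal 16 (not isolated)
Conditions: THF, −20 to 0 °C; then sat. aq NH4Cl, 0 °C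
Reagents that add atoms: none
Why: In this Weinreb ketone synthesis the five-membered magnesium chelate of the tetrahedral adduct survives until the buffered quench, which prevents over-addition, and the low temperature with near-neutral work-up avoids enolisation and retro-oxa-Michael epimerisation at C2.

**Compound list**

1 | (S)-malic acid, (2S)-2-hydroxybutanedioic acid | OC(=O)C[C@H](O)C(=O)O | starting material
2 | pentanal | CCCCC=O | starting material
3 | 2-[(2S,4S)-2-butyl-5-oxo-1,3-dioxolan-4-yl]acetic acid | OC(=O)C[C@@H]1O[C@H](CCCC)OC1=O | intermediate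
4 | methyl 2-[(2S,4S)-2-butyl-5-oxo-1,3-dioxolan-4-yl]acetate | COC(=O)C[C@@H]1O[C@H](CCCC)OC1=O | intermediate
5 | (2S)-4-methoxy-4-oxo-2-(pentyloxy)butanoic acid | COC(=O)C[C@H](OCCCCC)C(=O)O | intermediate
6 | (2S)-4-methoxy-4-oxo-2-(pentyloxy)butanoic isobutyl carbonic anhydride | COC(=O)C[C@H](OCCCCC)C(=O)OC(=O)OCC(C)C | intermediate (not isolated)
7 | methyl (3S)-5-diazo-4-oxo-3-(pentyloxy)pentanoate | COC(=O)C[C@H](OCCCCC)C(=O)C=[N+]=[N-] | intermediate
8 | methyl 2-[(2S,5R)-5-butyl-3-oxooxolan-2-yl]acetate | COC(=O)C[C@H]1C(=O)C[C@@H](CCCC)O1 | intermediate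
9 | methyl 2-[(2S,3S,5R)-5-butyl-3-hydroxyoxolan-2-yl]acetate | COC(=O)C[C@H]1[C@@H](O)C[C@@H](CCCC)O1 | intermediate (not isolated)
10 | (3aS,5R,6aS)-5-butylhexahydrofuro[3,2-b]furan-2-one | O=C1C[C@H]2[C@@H](O1)C[C@@H](CCCC)O2 | intermediate
11 | 2-[(2S,3S,5R)-5-butyl-3-hydroxyoxolan-2-yl]-N-methoxy-N-methylacetamide | CON(C)C(=O)C[C@H]1[C@@H](O)C[C@@H](CCCC)O1 | intermediate
12 | O-[(2S,3S,5R)-5-butyl-2-{2-[methoxy(methyl)amino]-2-oxoethyl}oxolan-3-yl] O-phenyl carbonothioate | CON(C)C(=O)C[C@H]1[C@@H](OC(=S)Oc2ccccc2)C[C@@H](CCCC)O1 | intermediate
13 | 2-[(2R,5R)-5-butyloxolan-2-yl]-N-methoxy-N-methylacetamide | CON(C)C(=O)C[C@H]1CC[C@@H](CCCC)O1 | intermediate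
14 | 1-bromotetradecane | CCCCCCCCCCCCCCBr | starting material
15 | tetradecylmagnesium bromide | CCCCCCCCCCCCCC[Mg]Br | intermediate
16 | bromomagnesium 1-[(2R,5R)-5-butyloxolan-2-yl]-2-[methoxy(methyl)amino]hexadecan-2-olate (C2' configuration undefined) | CCCCCCCCCCCCCCC(O[Mg]Br)(N(C)OC)C[C@H]1CC[C@@H](CCCC)O1 | intermediate (not isolated)
17 | 1-[(2R,5R)-5-butyloxolan-2-yl]hexadecan-2-one | CCCCCCCCCCCCCCC(=O)C[C@H]1CC[C@@H](CCCC)O1 | target

**Step count**

Total steps: 11. Longest linear sequence: 10 (steps 1 to 9 and 11).

**Steps most likely to fail**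

1. Step 5.
   - What may go wrong: the rhodium carbene may be diverted before it reaches the O–CH2 hydrogens, through capture by the ester carbonyl oxygen or dimerisation. The two diastereotopic hydrogens may also be poorly distinguished, which would erode the cis relation.
   - Fallback: the ring is built from the C5 side and the cis relation is set by hydrogenation. It sets out from pentanal 2 and comes back at 13.
   - Pentanal 2 is alkynylated with methyl propiolate (Et2Zn, Ti(OiPr)4, the BINOL antipode that gives the R carbinol) to methyl (4R)-4-hydroxyoct-2-ynoate F1.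
   - Hydrogenation (H2, Pd/C, EtOAc) gives methyl (4R)-4-hydroxyoctanoate F2, which closes with catalytic TsOH to (5R)-5-butyloxolan-2-one F3.
   - Addition of the lithium enolate of ethyl acetate (LiN(iPr)2, THF, −78 °C) gives ethyl 2-[(5R)-5-butyl-2-hydroxyoxolan-2-yl]acetate F4.
   - Catalytic TsOH in toluene over molecular sieves dehydrates F4 to ethyl (2E)-2-[(5R)-5-butyloxolan-2-ylidene]acetate F5.
   - Hydrogenation over Rh/Al2O3 from the face away from the butyl group should give ethyl 2-[(2R,5R)-5-butyloxolan-2-yl]acetate F6.
   - MeNH(OMe)·HCl/AlMe3 converts F6 into 13.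

2. Step 8.
   - What may go wrong: relactonisation of the γ-hydroxy Weinreb amide, with loss of the amine, may outrun thioacylation of the crowded all-cis alcohol.
   - Fallback: the carbonyl oxygen is removed without ever forming the alcohol. It sets out from ketone 8 and comes back at 13.
   - Ketone 8 is treated with ethane-1,2-dithiol and BF3·OEt2 (CH2Cl2, 0 °C) to give methyl 2-[(6S,8R)-8-butyl-7-oxa-1,4-dithiaspiro[4.4]nonan-6-yl]acetate F7.
   - Mozingo desulfurisation with Raney Ni in EtOH gives methyl 2-[(2R,5R)-5-butyloxolan-2-yl]acetate F8.
   - MeNH(OMe)·HCl/AlMe3 converts F8 into 13.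

3. Step 3.
   - What may go wrong: after ionisation of the acetal, proton loss to an enol ether or Lewis acid-induced β-elimination of the alkoxy group may compete with hydride transfer. Unreduced material would also hydrolyse back to the hydroxy acid on work-up.
   - Fallback: direct O-alkylation on an orthogonally protected malate. It sets out from 4 and comes back at 5.
   - Acid-catalysed alcoholysis of the activated ring acyl group of 4 (BnOH, catalytic TsOH, rt) gives 1-benzyl 4-methyl (2S)-2-hydroxybutanedioate F9.
   - Silver oxide-mediated alkylation (Ag2O, 1-iodopentane, molecular sieves, toluene, dark) gives 1-benzyl 4-methyl (2S)-2-(pentyloxy)butanedioate F10 without alkoxide formation.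
   - Hydrogenolysis of F10 (H2, Pd/C, EtOAc) frees only the proximal carboxyl to give 5.

**Further compounds**

F1 | step 5 | methyl (4R)-4-hydroxyoct-2-ynoate | CCCC[C@@H](O)C#CC(=O)OC
F2 | step 5 | methyl (4R)-4-hydroxyoctanoate | CCCC[C@@H](O)CCC(=O)OC
F3 | step 5 | (5R)-5-butyloxolan-2-one | CCCC[C@@H]1CCC(=O)O1
F4 | step 5 | ethyl 2-[(5R)-5-butyl-2-hydroxyoxolan-2-yl]acetate | CCOC(=O)CC1(O)CC[C@@H](CCCC)O1
F5 | step 5 | ethyl (2E)-2-[(5R)-5-butyloxolan-2-ylidene]acetate | CCOC(=O)/C=C1\CC[C@@H](CCCC)O1
F6 | step 5 | ethyl 2-[(2R,5R)-5-butyloxolan-2-yl]acetate | CCOC(=O)C[C@H]1CC[C@@H](CCCC)O1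
F7 | step 8 | methyl 2-[(6S,8R)-8-butyl-7-oxa-1,4-dithiaspiro[4.4]nonan-6-yl]acetate | COC(=O)C[C@H]1C2(SCCS2)C[C@@H](CCCC)O1
F8 | step 8 | methyl 2-[(2R,5R)-5-butyloxolan-2-yl]acetate | COC(=O)C[C@H]1CC[C@@H](CCCC)O1
F9 | step 3 | 1-benzyl 4-methyl (2S)-2-hydroxybutanedioate | COC(=O)C[C@H](O)C(=O)OCc1ccccc1
F10 | step 3 | 1-benzyl 4-methyl (2S)-2-(pentyloxy)butanedioate | COC(=O)C[C@H](OCCCCC)C(=O)OCc1ccccc1
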